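## The problem

The target, 2,4-dibromo-6-(3,6-dibromo-2-hydroxyphenoxy)phenol (16), is a diaryl ether of two bromophenols: ring A carries OH at C1, Br at C2 and C4 and the bridging oxygen at C6, and ring B carries the bridging oxygen at C1', Br at C2' and C5' and OH at C6'. There is no stereocentre and no stereogenic axis, so every question is one of regiochemistry and chemoselectivity. Ring A has the pattern that bromination of a 2-aryloxyphenol gives (ortho and para to OH), so it can be installed late by electrophilic substitution, provided ring B is then the less reactive ring. Ring B is the real difficulty: its bromines are para to each other and the position para to its OH (C3') is unsubstituted, whereas electrophilic bromination would attack C3' first. The ether oxygen is flanked by three ortho substituents (C1–OH, C2'–Br, C6'–OH), so a late Ullmann or SNAr union of two fully substituted halves is unattractive. Once the four C–Br bonds are in place, hydrogenolysis, zerovalent transition metals and alkyllithium reagents are excluded, and the free phenols over-brominate and oxidise easily. The feature that opens the structure is that C2'–C3'–C4'–C5' is a four-carbon diene with bromine at each end and C1'–C6' is a two-carbon unit bearing two heteroatoms, so ring B is a symmetric 2,5-dibromodiene plus a hetero-substituted alkyne, joined at C1'–C2' and C5'–C6'.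

## Retrosynthesis

**C6'–O of ring B (16 from 15).** The last bond cut is C6'–O, traced back to the C6'–B bond of pinacol boronate 15. Carrying this oxygen as a free phenol would make ring B compete in the ring A bromination. Carrying it as an ester costs two extra steps and invites acyl transfer between the two phenols. A boronate is not an activating group and needs no protection of its own. The forward reaction has to turn C–B into C–O without touching four C–Br bonds, which basic hydrogen peroxide does.

**C2–Br and C4–Br of ring A (15 from 14).** Both ring A bromines are cut together, leading to phenol 14. The free OH at C1 is required. With ring A as a bis-ether, the second bromine would go para to the bridging oxygen (C3), as in any 1,2-dialkoxyarene, and not to C2. The forward reaction must stop at two bromines and must spare ring B and its C–B bond.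

**O–benzyl bond on ring A (14 from 13).** The ring A phenol is masked as its 4-methoxybenzyl ether in 13. The group has to survive K2CO3 at 70 °C, n-BuLi at −78 °C and a thermal cycloaddition. It must then leave under conditions that spare C–Br and C–B. Hydrogenolysis would remove bromine, and boron trihalides (the usual reagents for plain benzyl or methyl ethers) would strip pinacol from boron. A benzyl ether cleaved by CF3CO2H meets all of this.

**C1'–C2' and C5'–C6' of ring B (13 from 2 and 11).** This is the central cut. Ring B is taken apart into 2,5-dibromothiophene 1,1-dioxide (2) and the aryloxyethynyl pinacol boronate 11. Cutting the diaryl ether instead would leave a ring B fragment whose 3,6-dibromo-1,2-dioxygenated pattern is just as inaccessible. Cutting the ring B C–Br bonds leads to substitutions that electrophilic chemistry cannot deliver. The cycloaddition cut removes a whole ring and all four of its substituents at once and leaves a symmetric diene and a linear alkyne. The forward reaction has to be a clean (4+2) process; regiochemistry is not at stake because the diene is symmetric.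

**C(sp)–B, the triple bond, O–C(vinyl) and O–benzyl (11 from 6 and 7; 6 from 4 and 5; 4 from 3).** The C–B bond of 11 comes from lithium acetylide 9 and borate ester 7. The triple bond comes from the (E)-1,2-dichlorovinyl ether 6 by elimination and chlorine–lithium exchange. Ether 6 comes from phenol 4 and trichloroethylene (5), which supplies C1' and C6' of the target. Phenol 4 is the mono-4-methoxybenzyl ether of catechol (3). Each of these steps is a standard operation on cheap materials.

**S=O bonds (2 from 1).** Dioxide 2 is the S,S-dioxide of commercial 2,5-dibromothiophene (1), so both ring B bromines are bought in their final positions.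

## Roads not taken

**Alternative 1:** The cut is made on ring A: the ether bond O–C6 and a C1–I bond that stands in for C1–OH. In the forward direction, fluoride would release the aryne from 2,4-dibromo-6-(trimethylsilyl)phenyl trifluoromethanesulfonate A2. The phenoxide of 3,6-dibromo-2-methoxyphenol A3 would add at C6, and the aryl anion at C1 would be trapped by a perfluoroalkyl iodide to give 1,4-dibromo-2-(3,5-dibromo-2-iodophenoxy)-3-methoxybenzene A1. Selective conversion of C–I to C–OH and demethylation would follow.

- Merits: it is convergent, it makes the hindered diaryl ether without copper or SNAr activation, the bromine next to the aryne steers the oxygen to C6, and both rings arrive fully brominated, so no late bromination has to discriminate between rings. In that last respect it is better than the chosen plan.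
- Weak points: A3 already contains the inaccessible ring B pattern, so the hard part is pushed into a building block. A2 is normally made by bromine–lithium exchange and silyl migration, which its own two bromines endanger. The aryl anion at C1 sits next to Br and can expel bromide to form a second aryne. The nucleophile is a doubly ortho-substituted phenoxide. Finally, one iodide must be hydroxylated in the presence of four bromides.
- Comparison: the chosen plan answers with commodity starting materials and with a key step that builds the difficult ring itself.

**Alternative 2:** Ring A is cut at C2–C3 and C5–C6. Base-mediated double condensation of 1-(3,6-dibromo-2-methoxyphenoxy)propan-2-one A5 with bromomalonaldehyde A6 would close ring A as 4-bromo-2-(3,6-dibromo-2-methoxyphenoxy)phenol A4. One ortho-bromination (the para position is already filled) and demethylation would finish the synthesis.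

- Merits: on paper this is the shortest road, about six steps with A3 as the source of A5, against eight here. Its endgame has no selectivity question and no sensitive organoboron or ynol ether. In these respects it is better.
- Weak points: this (3+3) phenol synthesis is reliable mainly when the dialdehyde carries a nitro group and the ketone is doubly activated. The bromo dialdehyde A6 is an acidic, base-labile partner. The unsymmetrical ketone must react once at its methyl and once at its aryloxymethylene carbon. A3 is again required, so the ring that forms is the easy one and the difficult ring is bought through directed-metalation chemistry.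
- Comparison: the chosen plan sets a cycloaddition driven by aromatisation and by gas loss against the shorter count, and it makes the difficult ring in that step.

**Alternative 3:** The two ring B bromines are cut back to carboxyl groups. Under 365 nm light the divalent copper carboxylates formed from 2-(3,5-dibromo-2-methoxyphenoxy)-3-methoxyterephthalic acid A8 would decarboxylate, and the two aryl radicals would take bromine from an N-bromo hydantoin. This would give 1,5-dibromo-3-(3,6-dibromo-2-methoxyphenoxy)-2-methoxybenzene A7, and double demethylation would give the target.

- Merits: like the chosen plan, it places the ring B bromines by connectivity. The para-dicarboxylated catechol core is a Kolbe–Schmitt-type pattern, and all intermediates are stable. Its robustness of intermediates is an advantage over the ynol ether boronate used here.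
- Weak points: A8 requires a hindered diaryl ether to a salicylate-type oxygen and differentiation of two adjacent oxygens. The step must succeed twice on one ring. The radical at C2' lies ortho to the aryloxy bridge and can cyclise onto ring A or abstract hydrogen. The ring A C–Br bonds are exposed to ultraviolet light.
- Comparison: the chosen plan creates the C2' and C5' positions already brominated in a closed-shell step, with no radical next to the ether.

Key step: step 5

## Route

**Step 1**
Reactants: 1 2,5-dibromothiophene
Product: 2 2,5-dibromothiophene 1,1-dioxide
Conditions: H2O2 (50% aq.), (CF3CO)2O (excess), CH2Cl2, 0 °C → rt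
Reagents that add atoms: hydrogen peroxide, OO
Why: Peracid S-oxidation of an electron-poor thiophene: trifluoroperacetic acid, generated in the flask from H2O2 and (CF3CO)2O, is strong enough to carry 2,5-dihalothiophenes through the sulfoxide to the sulfone, and the two α-bromines slow the self-dimerisation of the dioxide so that 2 should be isolable as a solid.

**Step 2**
Reactants: 3 catechol
Product: 4 2-[(4-methoxybenzyl)oxy]phenol
Conditions: 4-methoxybenzyl chloride (limiting), 3 (3 equiv), K2CO3, acetone, reflux
Reagents that add atoms: 4-methoxybenzyl chloride, COc1ccc(CCl)cc1
Why: Williamson ether synthesis on the catechol monoanion; the excess of 3 suppresses bis-alkylation and is removed by aqueous washing.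

**Step 3**
Reactants: 4 2-[(4-methoxybenzyl)oxy]phenol; 5 trichloroethylene
Product: 6 1-{[(E)-1,2-dichloroethenyl]oxy}-2-[(4-methoxybenzyl)oxy]benzene
Conditions: K2CO3, DMF, 70 °C
Reagents that add atoms: none
Why: Elimination–addition: K2CO3 converts 5 into dichloroacetylene, and anti addition of the phenoxide of 4 gives the (E)-1,2-dichlorovinyl ether, the standard precursor of ynol ethers; the benzyl-type ether is inert to K2CO3.

**Step 4**
Reactants: 6 1-{[(E)-1,2-dichloroethenyl]oxy}-2-[(4-methoxybenzyl)oxy]benzene; 7 2-isopropoxy-4,4,5,5-tetramethyl-1,3,2-dioxaborolane
Product: 11 2-({2-[(4-methoxybenzyl)oxy]phenoxy}ethynyl)-4,4,5,5-tetramethyl-1,3,2-dioxaborolane, via chloroalkynyl ether 8 (not isolated), via lithium acetylide 9 (not isolated), via lithium alkynylborate 10 (not isolated)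
Conditions: n-BuLi (2.1 equiv), THF, −78 °C; 7, −78 °C; HCl (1.0 equiv, Et2O), −78 °C → rt; filtration under Ar, no chromatography
Reagents that add atoms: none
Why: Vinylic deprotonation and loss of LiCl give 8, chlorine–lithium exchange gives 9 (the established dichlorovinyl ether route to metalated ynol ethers), and borylation with 7 followed by exactly one equivalent of anhydrous HCl collapses ate complex 10 to the alkynyl pinacol boronate; at −78 °C neither benzylic nor ring lithiation should compete.

**Step 5**
Reactants: 11 2-({2-[(4-methoxybenzyl)oxy]phenoxy}ethynyl)-4,4,5,5-tetramethyl-1,3,2-dioxaborolane; 2 2,5-dibromothiophene 1,1-dioxide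
Product: 13 2-(3,6-dibromo-2-{2-[(4-methoxybenzyl)oxy]phenoxy}phenyl)-4,4,5,5-tetramethyl-1,3,2-dioxaborolane, via bridged sulfone 12 (not isolated)
Conditions: 2 added slowly to 11 (1.5 equiv), PhMe, 4 Å MS, 80 °C, Ar sweep
Reagents that add atoms: none
Why: The LUMO of the sulfone diene 2 and the HOMO of the oxygen-substituted alkyne 11 combine in an inverse-electron-demand (4+2) cycloaddition that is concerted but asynchronous, with bonding most advanced at the alkyne carbon remote from oxygen (the future C6'). The resulting 7-thiabicyclo[2.2.1]hepta-2,5-diene 7,7-dioxide 12 should not accumulate, because cheletropic extrusion of SO2 is fast and irreversible at the reaction temperature and delivers ring B already aromatic. The closest known reaction types are the Diels–Alder/SO2-extrusion benzannulation of halogenated thiophene 1,1-dioxides with alkynes and the cycloaddition–extrusion benzannulations of alkynyl pinacol boronates with cyclopentadienones and 2-pyranones; this pair of partners has not been combined before, but each behaves within its known role. Ring B closes by intermolecular (4+2) cycloaddition, forming C1'–C2' and C5'–C6' in one step, followed by loss of the one-atom sulfur bridge. No stereocentre survives: the two bridgehead centres of 12 form as a racemate and vanish on aromatisation. Regioselectivity is not in question, since 2 is symmetric and either orientation of 11 gives the same arene with Br at C2' and C5', oxygen at C1' and boron at C6'. The step needs periselectivity, (4+2) over a stepwise (2+2) addition to one C=C of 2 and over dimerisation of 2; the α-bromines retard dimerisation, the boryl group tempers the nucleophilicity of the ynol ether, and slow addition of 2 to excess 11 keeps the cross reaction ahead.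

**Step 6**
Reactants: 13 2-(3,6-dibromo-2-{2-[(4-methoxybenzyl)oxy]phenoxy}phenyl)-4,4,5,5-tetramethyl-1,3,2-dioxaborolane
Product: 14 2-[3,6-dibromo-2-(4,4,5,5-tetramethyl-1,3,2-dioxaborolan-2-yl)phenoxy]phenol
Conditions: CF3CO2H, Et3SiH, CH2Cl2, 0 °C
Reagents that add atoms: none
Why: Acidolysis of a 4-methoxybenzyl aryl ether (SN1-type) with the benzyl cation reduced by the silane to 4-methylanisole; aryl bromides, the diaryl ether and the electron-poor, doubly ortho-substituted aryl–boron bond should tolerate brief exposure to CF3CO2H at 0 °C.

**Step 7**
Reactants: 14 2-[3,6-dibromo-2-(4,4,5,5-tetramethyl-1,3,2-dioxaborolan-2-yl)phenoxy]phenol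
Product: 15 2,4-dibromo-6-[3,6-dibromo-2-(4,4,5,5-tetramethyl-1,3,2-dioxaborolan-2-yl)phenoxy]phenol
Conditions: NBS (2.05 equiv), MeCN, 0 °C
Reagents that add atoms: N-bromosuccinimide, O=C1CCC(=O)N1Br
Why: Electrophilic aromatic bromination directed by the free OH of ring A to its para position (C4) and its only open ortho position (C2), as in the dibromination of guaiacol; ring B, with two bromines and a boronate in place of an OH, is far less reactive, NBS releases no HBr, and a pinacol boronate without an added activator resists ipso-bromodeboronation.

**Step 8**
Reactants: 15 2,4-dibromo-6-[3,6-dibromo-2-(4,4,5,5-tetramethyl-1,3,2-dioxaborolan-2-yl)phenoxy]phenol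
Product: 16 2,4-dibromo-6-(3,6-dibromo-2-hydroxyphenoxy)phenol
Conditions: H2O2 (30% aq.), NaOH (aq.), THF, 0 °C
Reagents that add atoms: hydrogen peroxide, OO
Why: Oxidation of an arylboronate with basic hydrogen peroxide (1,2-aryl shift from boron to oxygen, then B–O hydrolysis) converts C6'–B into C6'–OH at the same carbon; at 0 °C it is much faster than base-promoted protodeboronation and leaves the C–Br bonds and the ring A phenol untouched.

## Compound list

1 | 2,5-dibromothiophene | Brc1ccc(Br)s1 | starting material
2 | 2,5-dibromothiophene 1,1-dioxide | O=S1(=O)C(Br)=CC=C1Br | intermediate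
3 | catechol (benzene-1,2-diol) | Oc1ccccc1O | starting material
4 | 2-[(4-methoxybenzyl)oxy]phenol | COc1ccc(COc2ccccc2O)cc1 | intermediate
5 | trichloroethylene | ClC=C(Cl)Cl | starting material
6 | 1-{[(E)-1,2-dichloroethenyl]oxy}-2-[(4-methoxybenzyl)oxy]benzene | COc1ccc(COc2ccccc2O/C(Cl)=C\Cl)cc1 | intermediate
7 | 2-isopropoxy-4,4,5,5-tetramethyl-1,3,2-dioxaborolane | CC(C)OB1OC(C)(C)C(C)(C)O1 | starting material
8 | 1-[(chloroethynyl)oxy]-2-[(4-methoxybenzyl)oxy]benzene | COc1ccc(COc2ccccc2OC#CCl)cc1 | intermediate (not isolated)
9 | ({2-[(4-methoxybenzyl)oxy]phenoxy}ethynyl)lithium | COc1ccc(COc2ccccc2OC#C[Li])cc1 | intermediate (not isolated)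
10 | lithium isopropoxy(pinacolato)({2-[(4-methoxybenzyl)oxy]phenoxy}ethynyl)borate | [Li+].COc1ccc(COc2ccccc2OC#C[B-]2(OC(C)C)OC(C)(C)C(C)(C)O2)cc1 | intermediate (not isolated)
11 | 2-({2-[(4-methoxybenzyl)oxy]phenoxy}ethynyl)-4,4,5,5-tetramethyl-1,3,2-dioxaborolane | COc1ccc(COc2ccccc2OC#CB2OC(C)(C)C(C)(C)O2)cc1 | intermediate
12 | 1,4-dibromo-2-{2-[(4-methoxybenzyl)oxy]phenoxy}-3-(4,4,5,5-tetramethyl-1,3,2-dioxaborolan-2-yl)-7-thiabicyclo[2.2.1]hepta-2,5-diene 7,7-dioxide (racemic; bridgehead configuration fixed by the bicycle) | COc1ccc(COc2ccccc2OC2=C(B3OC(C)(C)C(C)(C)O3)C3(Br)C=CC2(Br)S3(=O)=O)cc1 | intermediate (not isolated)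
13 | 2-(3,6-dibromo-2-{2-[(4-methoxybenzyl)oxy]phenoxy}phenyl)-4,4,5,5-tetramethyl-1,3,2-dioxaborolane | COc1ccc(COc2ccccc2Oc2c(Br)ccc(Br)c2B2OC(C)(C)C(C)(C)O2)cc1 | intermediate
14 | 2-[3,6-dibromo-2-(4,4,5,5-tetramethyl-1,3,2-dioxaborolan-2-yl)phenoxy]phenol | Oc1ccccc1Oc1c(Br)ccc(Br)c1B1OC(C)(C)C(C)(C)O1 | intermediate
15 | 2,4-dibromo-6-[3,6-dibromo-2-(4,4,5,5-tetramethyl-1,3,2-dioxaborolan-2-yl)phenoxy]phenol | Oc1c(Br)cc(Br)cc1Oc1c(Br)ccc(Br)c1B1OC(C)(C)C(C)(C)O1 | intermediate
16 | 2,4-dibromo-6-(3,6-dibromo-2-hydroxyphenoxy)phenol | Oc1c(Br)cc(Br)cc1Oc1c(Br)ccc(Br)c1O | target

## Step count and risk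

Total step count: 8. Longest linear sequence: 7 steps (3 → 4 → 6 → 11 → 13 → 14 → 15 → 16); step 1 is the one-step side branch.

**Step 5 (key step).** The most likely failure is loss of periselectivity. The nucleophilic alkyne carbon may add stepwise to one vinyl sulfone C=C of 2 and close to a cyclobutene. Dimerisation of 2 may also compete, as may hydration of the ynol ether by acid formed from SO2 and adventitious water. The fallback gives up the ring construction and uses known arene chemistry. It sets out from 4, which is heated with commercial 1,4-dibromo-2-fluorobenzene (Cs2CO3, DMSO, 130 °C) in an SNAr reaction to give 1,4-dibromo-2-{2-[(4-methoxybenzyl)oxy]phenoxy}benzene F1. The ring B hydrogen flanked by the ether oxygen and a bromine (C6') is the most acidic, so it is removed with TMPMgCl·LiCl at −20 °C, where the ortho-bromoaryl magnesium species does not eliminate. Quenching with 7 returns to the route at 13.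

**Step 4.** The collapse of ate complex 10 with HCl may be accompanied by addition of HCl across the electron-rich triple bond. The push–pull alkyne may also hydrate or lose boron during isolation. The fallback moves the borylation to after ring formation. It sets out from 6, which is treated with n-BuLi as before and quenched with methanol to give the terminal ynol ether 1-(ethynyloxy)-2-[(4-methoxybenzyl)oxy]benzene F2. Cycloaddition of F2 with 2 under the conditions of step 5 (with loss of SO2) gives 1,4-dibromo-2-{2-[(4-methoxybenzyl)oxy]phenoxy}benzene F1. Magnesiation at C6' with TMPMgCl·LiCl and borylation with 7 then return to the route at 13.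

**Step 7.** Ipso-bromodeboronation at C6' (ortho to the ether oxygen) or bromination at C4' of ring B may compete once ring A has taken its first bromine. The fallback replaces the boronate by an ester as the deactivating group and sets out from 13. The C–B bond is oxidised first (H2O2, NaOH) to 3,6-dibromo-2-{2-[(4-methoxybenzyl)oxy]phenoxy}phenol F3, which is acetylated (Ac2O, pyridine, DMAP) to 3,6-dibromo-2-{2-[(4-methoxybenzyl)oxy]phenoxy}phenyl acetate F4. The benzyl-type ether is then removed (CF3CO2H, Et3SiH) to give 3,6-dibromo-2-(2-hydroxyphenoxy)phenyl acetate F5, which is kept away from base to prevent acetyl transfer to the ring A oxygen. Ring A is brominated with NBS to 3,6-dibromo-2-(3,5-dibromo-2-hydroxyphenoxy)phenyl acetate F6, and methanolysis (K2CO3, MeOH) returns to the route at 16.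

**Step 1.** Oxidation of the deactivated thiophene may stall at the sulfoxide stage, which dimerises readily, or the dioxide may decompose on concentration. The fallback makes the sulfone on an electron-rich thiophene and introduces bromine afterwards. It sets out from 1. Double bromine–lithium exchange (n-BuLi) and silylation (Me3SiCl) give 2,5-bis(trimethylsilyl)thiophene F7. mCPBA oxidises F7 smoothly to 2,5-bis(trimethylsilyl)thiophene 1,1-dioxide F8. Ipso-bromodesilylation with Br2 and AgBF4 returns to the route at 2.

## Further compounds

F1 | step 5 | 1,4-dibromo-2-{2-[(4-methoxybenzyl)oxy]phenoxy}benzene | COc1ccc(COc2ccccc2Oc2cc(Br)ccc2Br)cc1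
F2 | step 4 | 1-(ethynyloxy)-2-[(4-methoxybenzyl)oxy]benzene | COc1ccc(COc2ccccc2OC#C)cc1
F3 | step 7 | 3,6-dibromo-2-{2-[(4-methoxybenzyl)oxy]phenoxy}phenol | COc1ccc(COc2ccccc2Oc2c(Br)ccc(Br)c2O)cc1
F4 | step 7 | 3,6-dibromo-2-{2-[(4-methoxybenzyl)oxy]phenoxy}phenyl acetate | COc1ccc(COc2ccccc2Oc2c(Br)ccc(Br)c2OC(C)=O)cc1
F5 | step 7 | 3,6-dibromo-2-(2-hydroxyphenoxy)phenyl acetate | CC(=O)Oc1c(Br)ccc(Br)c1Oc1ccccc1O
F6 | step 7 | 3,6-dibromo-2-(3,5-dibromo-2-hydroxyphenoxy)phenyl acetate | CC(=O)Oc1c(Br)ccc(Br)c1Oc1cc(Br)cc(Br)c1O
F7 | step 1 | 2,5-bis(trimethylsilyl)thiophene | C[Si](C)(C)c1ccc([Si](C)(C)C)s1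
F8 | step 1 | 2,5-bis(trimethylsilyl)thiophene 1,1-dioxide | C[Si](C)(C)C1=CC=C([Si](C)(C)C)S1(=O)=O
A1 | alternative 1 | 1,4-dibromo-2-(3,5-dibromo-2-iodophenoxy)-3-methoxybenzene | COc1c(Br)ccc(Br)c1Oc1cc(Br)cc(Br)c1I
A2 | alternative 1 | 2,4-dibromo-6-(trimethylsilyl)phenyl trifluoromethanesulfonate | C[Si](C)(C)c1cc(Br)cc(Br)c1OS(=O)(=O)C(F)(F)F
A3 | alternative 1 | 3,6-dibromo-2-methoxyphenol | COc1c(Br)ccc(Br)c1O
A4 | alternative 2 | 4-bromo-2-(3,6-dibromo-2-methoxyphenoxy)phenol | COc1c(Br)ccc(Br)c1Oc1cc(Br)ccc1O
A5 | alternative 2 | 1-(3,6-dibromo-2-methoxyphenoxy)propan-2-one | CC(=O)COc1c(Br)ccc(Br)c1OC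
A6 | alternative 2 | bromomalonaldehyde (2-bromopropanedial) | O=CC(Br)C=O
A7 | alternative 3 | 1,5-dibromo-3-(3,6-dibromo-2-methoxyphenoxy)-2-methoxybenzene | COc1c(Br)cc(Br)cc1Oc1c(Br)ccc(Br)c1OC
A8 | alternative 3 | 2-(3,5-dibromo-2-methoxyphenoxy)-3-methoxyterephthalic acid | COc1c(Br)cc(Br)cc1Oc1c(C(=O)O)ccc(C(=O)O)c1OC
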